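Everything rests on cutting ring A of the flavone at C4a–C8a and C5–C6. The feature exploited is the substitution pattern of this ring. Five of its six carbons are substituted, the oxygens on C5 (OMe), C7 (OH) and C8a (O1 of ring C) are all chemically distinct, and C6, wedged between two of them, holds C2' of the piperidine. A Danheiser benzannulation inserts the two carbons of a 1-methoxyalkyne that already bears the C4–C3–C2–Ph chain into a cyclobutenone. It thereby assembles the complete ring in one thermal operation, leaving only C8a–OH free. The precursor is a 3-silyloxycyclobutenone carrying the N-Boc-piperidin-2-yl group of L-pipecolic acid on C2.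

Key step: step 6

**Conventions, assumption and design decisions**
- Numbering: flavone numbering is used for the chromenone and primed numbers for the piperidine.
- Stereochemical bookkeeping: the target is (S) at C2'. Replacing CO2H of L-pipecolic acid by an sp or sp2 carbon leaves the order N > C(sp/sp2) > C3' > H unchanged. The only step that changes the bond from C2' to that carbon (step 2) is a 1,2-shift with retention. The descriptor therefore stays (S) in every compound.
- Assumption: C4 is carried as a mixture of carbinol epimers, because it ends as the C4 carbonyl.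
- Atom map of the annulation:
  - cyclobutenone C=O becomes C8a–OH
  - cyclobutenone CH2 becomes C8–H
  - the silyloxy-bearing carbon becomes C7
  - the piperidinyl-bearing carbon becomes C6
  - the MeO-bearing alkyne carbon becomes C5
  - the other alkyne carbon becomes C4a
- Silyl groups: C4–O carries TES and C7–O carries TIPS. The carbinol can then be freed and oxidised while C7–O is still capped. A free 2,4-dihydroxybenzylic propargylic alcohol would be very prone to quinone methide formation.
- Ketene source: ketene is supplied as salt-free gas from acetone cracking (toxic gas, closed line in a hood). An acyl chloride–amine mixture would endanger the silyl ynol ether.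
- Nitrogen protection: nitrogen stays a carbamate until the end, because a basic amine would add to every ketene on the pathway.
- Choice of ynol ether: the methyl ether has no β-hydrogen and so cannot undergo retro-ene loss on heating.

**Route**

Step 1
Reactants: 1 (S)-1-(tert-butoxycarbonyl)piperidine-2-carboxylic acid
Product: 2 1-tert-butyl 2-methyl (S)-piperidine-1,2-dicarboxylate
Conditions: MeI, K2CO3, DMF, rt
Reagents that add atoms: iodomethane, CI
Why: Carboxylate O-alkylation (SN2 esterification) under mildly basic conditions should give the methyl ester needed for the homologation, and the urethane-protected C2' centre is not epimerised because neither an oxazolone nor an enolate can form under these conditions.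

Step 2
Reactants: 2 1-tert-butyl 2-methyl (S)-piperidine-1,2-dicarboxylate
Product: 5 tert-butyl (S)-2-[(triisopropylsilyloxy)ethynyl]piperidine-1-carboxylate, via lithium dibromoenolate 3 (not isolated), via lithium ynolate 4 (not isolated)
Conditions: CH2Br2, LiTMP, THF, −78 °C; add 2; LiN(SiMe3)2, −78 °C; n-BuLi, −78 → 0 °C; TIPSCl, −78 °C → rt
Reagents that add atoms: dibromomethane, BrCBr; triisopropylsilyl chloride, CC(C)[Si](Cl)(C(C)C)C(C)C
Why: Kowalski ynolate synthesis, in which LiCHBr2 is acylated by the ester and deprotonation gives dibromoenolate 3, bromine–lithium exchange then sets off a carbenoid 1,2-shift in which the piperidin-2-yl group migrates with retention at C2' to give ynolate 4, and the bulky chlorosilane should silylate 4 on oxygen rather than on carbon.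

Step 3
Reactants: 5 tert-butyl (S)-2-[(triisopropylsilyloxy)ethynyl]piperidine-1-carboxylate; 6 acetone
Product: 8 tert-butyl (S)-2-[4-oxo-2-(triisopropylsilyloxy)cyclobut-1-en-1-yl]piperidine-1-carboxylate, via ketene 7 (not isolated)
Conditions: ketene gas (acetone, hot-wire generator, ca. 700 °C) passed into 5, MeCN, 0 °C → rt
Reagents that add atoms: none
Why: Ketene–alkyne [2+2] cycloaddition, well known for triisopropylsilyl ynol ethers, in which the nucleophilic alkyne carbon (the one bearing C2') attacks the ketene carbonyl carbon, so only the 2-piperidinyl-3-silyloxy regioisomer is expected, and salt-free ketene gas avoids the acylation, desilylation and ketene oligomerisation that an acyl chloride–amine mixture would invite.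

Step 4
Reactants: 9 chloroacetaldehyde dimethyl acetal (2-chloro-1,1-dimethoxyethane); 10 3-phenylpropiolaldehyde
Product: 12 1-methoxy-5-phenylpenta-1,4-diyn-3-ol (racemic), via lithium methoxyacetylide 11 (not isolated)
Conditions: 9, LiNEt2 (3.1 equiv), THF, −78 → 0 °C; then 10, −78 °C; aq NaHCO3 quench
Reagents that add atoms: none
Why: Base-induced loss of MeOH and HCl from the chloroacetal followed by deprotonation is the standard entry to lithium alkoxyacetylides, and 1,2-addition of 11 to the ynal at −78 °C should outrun aza-Michael addition of the liberated Et2NH, the carbinol centre being formed racemic on purpose because it ends as the C4 carbonyl.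

Step 5
Reactants: 12 1-methoxy-5-phenylpenta-1,4-diyn-3-ol
Product: 13 triethyl[(1-methoxy-5-phenylpenta-1,4-diyn-3-yl)oxy]silane (racemic)
Conditions: TESCl, imidazole, CH2Cl2, 0 °C; Et3N-deactivated silica
Reagents that add atoms: triethylsilyl chloride, CC[Si](Cl)(CC)CC
Why: Imidazole-mediated silylation of a secondary alcohol under non-acidic conditions (so that no Meyer–Schuster rearrangement of the ynol ether carbinol is triggered) masks the hydroxyl that would otherwise quench the ketenes of step 6, and TES is chosen because it can later be removed beside an aryl TIPS ether.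

Step 6
Reactants: 8 tert-butyl (S)-2-[4-oxo-2-(triisopropylsilyloxy)cyclobut-1-en-1-yl]piperidine-1-carboxylate; 13 triethyl[(1-methoxy-5-phenylpenta-1,4-diyn-3-yl)oxy]silane
Product: 18 tert-butyl (S)-2-{4-hydroxy-2-methoxy-3-[3-phenyl-1-(triethylsilyloxy)prop-2-yn-1-yl]-6-(triisopropylsilyloxy)phenyl}piperidine-1-carboxylate, via vinylketene 14 (not isolated), via vinylcyclobutenone 15 (not isolated), via dienylketene 16 (not isolated), via cyclohexadienone 17 (not isolated)
Conditions: 13 (1.5 equiv), toluene (ca. 1 M), base-washed sealed tube, 80 → 115 °C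
Reagents that add atoms: none
Why: Heating opens 8 by 4π electrocyclic cleavage of its C(=O)–CH2 bond to vinylketene 14, which adds across the methoxyalkyne of 13 in a [2+2] event (new bonds C8a–C4a and C6–C5) to give vinylcyclobutenone 15, and a second 4π opening severs the old C8a–C6 bond to give dienylketene 16. Ring A then closes by 6π electrocyclisation of 16, which re-forms C8–C8a, and dienone 17 tautomerises to phenol 18. This is the Danheiser benzannulation of cyclobutenones with alkoxyalkynes, whose closest relatives are annulations of 2,3-disubstituted cyclobutenones and of alkoxy- or silyloxyalkyne partners, the 3-silyloxy group on the four-membered ring being the less explored variable. No lasting stereocentre is created, since the quaternary carbon of 15 is erased on aromatisation, C4 stays an epimeric mixture, and C2' never takes part in bond making or sits at an enolisable position, so it keeps its (S) configuration. The step needs regioselectivity in the [2+2] event, secured by the polarisation of the ynol ether (the carbon remote from OMe is the nucleophile and attacks the ketene carbonyl carbon), and chemoselectivity between the two triple bonds, secured by the far lower nucleophilicity of the phenyl-substituted alkyne. The methyl ynol ether cannot fragment by a retro-ene path, and an excess of 13 at high concentration favours capture of 14 over acylation of the product phenol.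

Step 7
Reactants: 18 tert-butyl (S)-2-{4-hydroxy-2-methoxy-3-[3-phenyl-1-(triethylsilyloxy)prop-2-yn-1-yl]-6-(triisopropylsilyloxy)phenyl}piperidine-1-carboxylate
Product: 19 tert-butyl (S)-2-[4-hydroxy-3-(1-hydroxy-3-phenylprop-2-yn-1-yl)-2-methoxy-6-(triisopropylsilyloxy)phenyl]piperidine-1-carboxylate
Conditions: HF·pyridine, excess pyridine, THF, 0 °C; used without chromatography
Reagents that add atoms: none
Why: Buffered HF desilylation distinguishes the two silyl ethers by size as well as by type, since under mildly acidic fluoride conditions a secondary alkyl TES ether is cleaved much faster than a hindered aryl TIPS ether, and keeping C7–O silylated holds back quinone methide formation from the freed carbinol.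

Step 8
Reactants: 19 tert-butyl (S)-2-[4-hydroxy-3-(1-hydroxy-3-phenylprop-2-yn-1-yl)-2-methoxy-6-(triisopropylsilyloxy)phenyl]piperidine-1-carboxylate
Product: 20 tert-butyl (S)-2-[4-hydroxy-2-methoxy-3-(3-phenylprop-2-ynoyl)-6-(triisopropylsilyloxy)phenyl]piperidine-1-carboxylate
Conditions: activated MnO2, CH2Cl2, rt
Reagents that add atoms: none
Why: MnO2 oxidation of a doubly activated (benzylic and propargylic) alcohol is a mild heterogeneous reaction known for 1-(2-hydroxyaryl)prop-2-yn-1-ols, it leaves phenol, carbamate and silyl ether alone, and it erases the C4 stereocentre so that both epimers converge on one ynone.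

Step 9
Reactants: 20 tert-butyl (S)-2-[4-hydroxy-2-methoxy-3-(3-phenylprop-2-ynoyl)-6-(triisopropylsilyloxy)phenyl]piperidine-1-carboxylate
Product: 23 tert-butyl (S)-2-(7-hydroxy-5-methoxy-4-oxo-2-phenyl-4H-chromen-6-yl)piperidine-1-carboxylate, via enaminone 21 (not isolated), via TIPS-protected flavone 22 (not isolated)
Conditions: Et2NH, EtOH, 60 °C; concentrate; Bu4NF/AcOH, THF, 0 °C
Reagents that add atoms: none
Why: Aza-Michael addition of Et2NH to the ynone gives enaminone 21, in which C8a–OH can only attack C2 by addition–elimination, so the six-membered pyranone (formal 6-endo closure) forms and the 5-exo aurone pathway of simple base catalysis is shut out, after which acetic acid-buffered fluoride cleaves the aryl TIPS ether of 22 without exposing C2' to a strongly basic phenoxide medium.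

Step 10
Reactants: 23 tert-butyl (S)-2-(7-hydroxy-5-methoxy-4-oxo-2-phenyl-4H-chromen-6-yl)piperidine-1-carboxylate
Product: 25 (S)-7-hydroxy-5-methoxy-6-(1-methylpiperidin-2-yl)-2-phenyl-4H-chromen-4-one, via piperidinium trifluoroacetate 24 (not isolated)
Conditions: TFA, CH2Cl2, 0 °C; concentrate; 37% aq HCHO, NaBH(OAc)3, MeCN, 0 °C → rt
Reagents that add atoms: formaldehyde, C=O
Why: Acidolysis of the Boc carbamate followed by reductive amination of the secondary ammonium salt 24 with formaldehyde and NaBH(OAc)3 installs N-methyl without reducing the chromenone, and since no bond to C2' is broken and the temperature stays low enough to prevent retro-Mannich opening of the ortho-hydroxybenzylic amine, the (S) configuration is retained.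

**Compound list**

1 | (S)-1-(tert-butoxycarbonyl)piperidine-2-carboxylic acid | OC(=O)[C@@H]1CCCCN1C(=O)OC(C)(C)C | starting material
2 | 1-tert-butyl 2-methyl (S)-piperidine-1,2-dicarboxylate | COC(=O)[C@@H]1CCCCN1C(=O)OC(C)(C)C | intermediate
3 | lithium (S)-2,2-dibromo-1-[1-(tert-butoxycarbonyl)piperidin-2-yl]ethen-1-olate | [Li+].[O-]C(=C(Br)Br)[C@@H]1CCCCN1C(=O)OC(C)(C)C | intermediate
4 | lithium (S)-2-[1-(tert-butoxycarbonyl)piperidin-2-yl]ethyn-1-olate | [Li+].[O-]C#C[C@@H]1CCCCN1C(=O)OC(C)(C)C | intermediate
5 | tert-butyl (S)-2-[(triisopropylsilyloxy)ethynyl]piperidine-1-carboxylate | CC(C)[Si](OC#C[C@@H]1CCCCN1C(=O)OC(C)(C)C)(C(C)C)C(C)C | intermediate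
6 | acetone | CC(C)=O | starting material
7 | ketene | C=C=O | intermediate
8 | tert-butyl (S)-2-[4-oxo-2-(triisopropylsilyloxy)cyclobut-1-en-1-yl]piperidine-1-carboxylate | O=C1CC(O[Si](C(C)C)(C(C)C)C(C)C)=C1[C@@H]1CCCCN1C(=O)OC(C)(C)C | intermediate
9 | chloroacetaldehyde dimethyl acetal | COC(CCl)OC | starting material
10 | 3-phenylpropiolaldehyde | O=CC#Cc1ccccc1 | starting material
11 | lithium methoxyacetylide | [Li+].[C-]#COC | intermediate
12 | 1-methoxy-5-phenylpenta-1,4-diyn-3-ol (racemic) | COC#CC(O)C#Cc1ccccc1 | intermediate
13 | triethyl[(1-methoxy-5-phenylpenta-1,4-diyn-3-yl)oxy]silane (racemic) | COC#CC(O[Si](CC)(CC)CC)C#Cc1ccccc1 | intermediate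
14 | tert-butyl (S)-2-[1-oxo-3-(triisopropylsilyloxy)buta-1,3-dien-2-yl]piperidine-1-carboxylate (vinylketene) | O=C=C(C(=C)O[Si](C(C)C)(C(C)C)C(C)C)[C@@H]1CCCCN1C(=O)OC(C)(C)C | intermediate
15 | tert-butyl (S)-2-{2-methoxy-4-oxo-3-[3-phenyl-1-(triethylsilyloxy)prop-2-yn-1-yl]-1-[1-(triisopropylsilyloxy)ethenyl]cyclobut-2-en-1-yl}piperidine-1-carboxylate (ring and carbinol centres unassigned) | O=C1C(C(O[Si](CC)(CC)CC)C#Cc2ccccc2)=C(OC)C1(C(=C)O[Si](C(C)C)(C(C)C)C(C)C)[C@@H]1CCCCN1C(=O)OC(C)(C)C | intermediate
16 | dienylketene O=C=C(C4 chain)–C(OMe)=C(N-Boc-piperidin-2-yl)–C(OTIPS)=CH2, silyloxyvinyl group cis to the ketene arm, (S) at C2' | O=C=C(C(O[Si](CC)(CC)CC)C#Cc1ccccc1)/C(OC)=C(\C(=C)O[Si](C(C)C)(C(C)C)C(C)C)[C@@H]1CCCCN1C(=O)OC(C)(C)C | intermediate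
17 | cyclohexa-2,4-dien-1-one tautomer of 18, (S) at C2' | O=C1CC(O[Si](C(C)C)(C(C)C)C(C)C)=C([C@@H]2CCCCN2C(=O)OC(C)(C)C)C(OC)=C1C(O[Si](CC)(CC)CC)C#Cc1ccccc1 | intermediate
18 | tert-butyl (S)-2-{4-hydroxy-2-methoxy-3-[3-phenyl-1-(triethylsilyloxy)prop-2-yn-1-yl]-6-(triisopropylsilyloxy)phenyl}piperidine-1-carboxylate (C4 epimers) | Oc1cc(O[Si](C(C)C)(C(C)C)C(C)C)c([C@@H]2CCCCN2C(=O)OC(C)(C)C)c(OC)c1C(O[Si](CC)(CC)CC)C#Cc1ccccc1 | intermediate
19 | tert-butyl (S)-2-[4-hydroxy-3-(1-hydroxy-3-phenylprop-2-yn-1-yl)-2-methoxy-6-(triisopropylsilyloxy)phenyl]piperidine-1-carboxylate (C4 epimers) | Oc1cc(O[Si](C(C)C)(C(C)C)C(C)C)c([C@@H]2CCCCN2C(=O)OC(C)(C)C)c(OC)c1C(O)C#Cc1ccccc1 | intermediate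
20 | tert-butyl (S)-2-[4-hydroxy-2-methoxy-3-(3-phenylprop-2-ynoyl)-6-(triisopropylsilyloxy)phenyl]piperidine-1-carboxylate | Oc1cc(O[Si](C(C)C)(C(C)C)C(C)C)c([C@@H]2CCCCN2C(=O)OC(C)(C)C)c(OC)c1C(=O)C#Cc1ccccc1 | intermediate
21 | tert-butyl (S)-2-{3-[3-(diethylamino)-3-phenylprop-2-enoyl]-4-hydroxy-2-methoxy-6-(triisopropylsilyloxy)phenyl}piperidine-1-carboxylate | CCN(CC)C(=CC(=O)c1c(O)cc(O[Si](C(C)C)(C(C)C)C(C)C)c([C@@H]2CCCCN2C(=O)OC(C)(C)C)c1OC)c1ccccc1 | intermediate
22 | tert-butyl (S)-2-[5-methoxy-4-oxo-2-phenyl-7-(triisopropylsilyloxy)-4H-chromen-6-yl]piperidine-1-carboxylate | COc1c([C@@H]2CCCCN2C(=O)OC(C)(C)C)c(O[Si](C(C)C)(C(C)C)C(C)C)cc2oc(-c3ccccc3)cc(=O)c12 | intermediate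
23 | tert-butyl (S)-2-(7-hydroxy-5-methoxy-4-oxo-2-phenyl-4H-chromen-6-yl)piperidine-1-carboxylate | COc1c([C@@H]2CCCCN2C(=O)OC(C)(C)C)c(O)cc2oc(-c3ccccc3)cc(=O)c12 | intermediate
24 | (S)-7-hydroxy-5-methoxy-2-phenyl-6-(piperidin-2-yl)-4H-chromen-4-one trifluoroacetate | COc1c([C@@H]2CCCCN2)c(O)cc2oc(-c3ccccc3)cc(=O)c12.OC(=O)C(F)(F)F | intermediate
25 | (S)-7-hydroxy-5-methoxy-6-(1-methylpiperidin-2-yl)-2-phenyl-4H-chromen-4-one | COc1c([C@@H]2CCCCN2C)c(O)cc2oc(-c3ccccc3)cc(=O)c12 | target

**Step count**

Total step count: 10. Longest linear sequence: 8 steps (steps 1, 2, 3, 6, 7, 8, 9, 10).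

**The three steps most likely to fail**

1. **Step 6 (key step).**
   - What may go wrong:
     - The vinylogous silyl ester character of 8 may slow the first ring opening.
     - The crowded, doubly substituted ketene may be captured only slowly by the branched ynol ether. Interception by the carbamate carbonyl oxygen, ketene dimerisation or acylation of the product phenol could then take over.
     - The skipped diyne may also erode on prolonged heating.
   - First remedy: irradiating 8 at ambient temperature before heating can start the opening.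
   - Fallback (sets out from 8 and 11, comes back at 19): the annulation is run with a slim, robust ynol ether, and the phenylethynyl unit is attached afterwards. Acetylide 11 is added to paraformaldehyde to give 3-methoxyprop-2-yn-1-ol F1, which is silylated (TESCl, imidazole) to triethyl[(3-methoxyprop-2-yn-1-yl)oxy]silane F2. Heating F2 with 8 in toluene should give the C4a-silyloxymethyl phenol F3. Buffered HF·pyridine frees the salicyl alcohol F4, and MnO2 oxidises it to the salicylaldehyde F5. Lithium phenylacetylide F6 (from phenylacetylene and n-BuLi, 2.2 equiv, THF, −78 °C) then adds to the formyl group to give 19.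

2. **Step 2.**
   - What may go wrong:
     - The carbenoid rearrangement may be incomplete.
     - The organolithium reagents may attack the carbamate.
     - Residual amide base may enolise ester 2, eroding C2'.
     - Silylation may occur on carbon instead of oxygen.
   - Fallback (sets out from 2, comes back at 4): the ynolate is made by oxidising a terminal alkyne instead of by rearrangement. i-Bu2AlH (toluene, −78 °C) reduces 2 to (S)-N-Boc-piperidine-2-carbaldehyde F7. Ohira–Bestmann homologation (dimethyl 1-diazo-2-oxopropylphosphonate, K2CO3, MeOH, 0 °C) gives (S)-N-Boc-2-ethynylpiperidine F8, at which stage the enantiopurity should be checked. n-BuLi converts it into the lithium acetylide F9. Lithium tert-butyl peroxide F10 (from t-BuOOH and LiN(SiMe3)2, THF, −78 → 0 °C) transfers oxygen to F9 to give ynolate 4, which is silylated with TIPSOTf to 5.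

3. **Step 7.**
   - What may go wrong:
     - The freed, doubly activated carbinol may ionise towards a quinone methide.
     - The aryl TIPS group may be lost alongside TES.
   - Fallback (sets out from 18, comes back at 20): the silyl ether is oxidised without ever freeing the alcohol. DDQ (CH2Cl2, pH 7 buffer, 0 °C) abstracts hydride from C4–H of the electron-rich benzylic silyl ether. Hydrolysis of the silyloxocarbenium ion then gives ynone 20 directly. This is the known oxidative cleavage of benzylic, allylic and propargylic silyl ethers. C2'–H is expected to be spared because its two ortho neighbours hold it in the arene plane.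

**Further compounds**

F1 | step 6 | 3-methoxyprop-2-yn-1-ol | COC#CCO
F2 | step 6 | triethyl[(3-methoxyprop-2-yn-1-yl)oxy]silane | COC#CCO[Si](CC)(CC)CC
F3 | step 6 | tert-butyl (S)-2-{4-hydroxy-2-methoxy-3-[(triethylsilyloxy)methyl]-6-(triisopropylsilyloxy)phenyl}piperidine-1-carboxylate | Oc1cc(O[Si](C(C)C)(C(C)C)C(C)C)c([C@@H]2CCCCN2C(=O)OC(C)(C)C)c(OC)c1CO[Si](CC)(CC)CC
F4 | step 6 | tert-butyl (S)-2-[4-hydroxy-3-(hydroxymethyl)-2-methoxy-6-(triisopropylsilyloxy)phenyl]piperidine-1-carboxylate | Oc1cc(O[Si](C(C)C)(C(C)C)C(C)C)c([C@@H]2CCCCN2C(=O)OC(C)(C)C)c(OC)c1CO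
F5 | step 6 | tert-butyl (S)-2-[3-formyl-4-hydroxy-2-methoxy-6-(triisopropylsilyloxy)phenyl]piperidine-1-carboxylate | Oc1cc(O[Si](C(C)C)(C(C)C)C(C)C)c([C@@H]2CCCCN2C(=O)OC(C)(C)C)c(OC)c1C=O
F6 | step 6 | lithium phenylacetylide | [Li+].[C-]#Cc1ccccc1
F7 | step 2 | tert-butyl (S)-2-formylpiperidine-1-carboxylate | O=C[C@@H]1CCCCN1C(=O)OC(C)(C)C
F8 | step 2 | tert-butyl (S)-2-ethynylpiperidine-1-carboxylate | C#C[C@@H]1CCCCN1C(=O)OC(C)(C)C
F9 | step 2 | lithium acetylide of tert-butyl (S)-2-ethynylpiperidine-1-carboxylate | [Li+].[C-]#C[C@@H]1CCCCN1C(=O)OC(C)(C)C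
F10 | step 2 | lithium tert-butyl peroxide | [Li+].CC(C)(C)O[O-]
F0 | step 7 | none | none
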